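Skeleton numbering used throughout (not von Baeyer numbering): seven-membered ring C1(=CH2)–C2–C3(O-acyl)–C4(H)–C5(CH3)–C9–C10(OH); five-membered ring C4–C5–C6–C7–C8(OH)(isopropyl). "β" is the face of the C5 methyl group, "α" the face of the C4 hydrogen.

## Analysis of the target

Target 23 is a trans-fused bicyclo[5.3.0]decane (hydroazulene, daucane type) in which a cycloheptane and a cyclopentane share the C4–C5 bond. It has five stereocentres: C3 (S, vanillate ester), C4 (S, ring-fusion hydrogen), C5 (R, quaternary, angular methyl), C8 (R, tertiary alcohol bearing isopropyl) and C10 (S, allylic alcohol beside the exocyclic C1 methylene). C8 and C3 both sit on C4 and C5 is its other neighbour, so four of the five centres form one congested cluster, while C10 is insulated from it by the C9 methylene. Relative to the β-methyl on C5, the C8 hydroxyl is β, and H4, the C3 oxygen and the C10 oxygen are α. On the cyclopentane the C4–C3 bond is therefore cis to the C5 methyl and to the C8 hydroxyl, and the C3–O/C4–C5 relation is that of an anti aldol along C8–C4–C3–C2. Sensitive groups are the 2-methylene-1-ol unit (ionisation, alkene migration into the ring), the tertiary alcohol (dehydration), and the aryl ester with its free phenol (bases, nucleophiles, aluminium and magnesium reagents). The difficulties are the quaternary C5 flanked by two further substituted carbons, the seven-membered ring, and the fact that only one of three hydroxyls is acylated. The strategy rests on one feature: C5, C4 and C8 are the β-carbon, α-carbon and carbonyl carbon of a cyclopentanone, so the C5 methyl and the C3 carbinol chain can be added across a cyclopentenone. C2–C1 and C9–C10 are then two side arms that can be joined at C1=C10.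

## Retrosynthetic reasoning

**Ester last (23 ⇐ 22 ⇐ 17 + 20).** The C3–O acyl bond is cut first. The aryl ester would not survive the organometallic and aluminium amide reagents needed earlier. The phenol of 18 must be masked, as in 20, so that the acid cannot acylate itself. A silyl ether on the phenol and on C10 lets one fluoride treatment of 22 release both. Activation as the mixed anhydride 21 suits the hindered C3 hydroxyl of 17.

**Differentiating C3-OH from C10-OH (17 ⇐ 16 ⇐ 15).** Once the C10 hydroxyl exists it is less hindered than the C3 hydroxyl, so a direct selective acylation of a C3,C10-diol cannot be trusted. C3 therefore carries a labile triethylsilyl group from early on. C10 is capped in 16 with a more robust silyl group, and the C3 group is then removed selectively to give 17. This costs two steps and buys an unambiguous acylation site.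

**Exocyclic methylene and C10 carbinol (15 ⇐ 14 ⇐ 13).** The C1=CH2/C10-OH pair is the product of a base-promoted β-elimination of a C1–C10 epoxide in which a methyl proton on C1 is removed and the C1–O bond breaks. The C10–O bond is untouched, so C10 is set by the face of epoxidation of the trisubstituted alkene 13. In the trans-fused ring the axial C5 methyl covers the β face at C10 and the C3 substituent is equatorial, so a peracid should attack the α face, as required. Allylic oxidation of 13 was not chosen because it would functionalise C2 or the methyl group rather than C10.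

**Seven-membered ring (13 ⇐ 12).** The ring is opened at C1=C10 because this is the only ring bond whose cleavage leaves two simple, unfunctionalised arms: a methallyl group on C3 and an allyl group on C5. The forward ring-closing metathesis has to form a trisubstituted cycloheptene trans-fused to the cyclopentane. It forms no stereocentre.

**C8 (12 ⇐ 10 + 11; 10 ⇐ 9).** The C8–isopropyl bond is cut to reveal the cyclopentanone 10. The nucleophile from 11 must enter anti to the C4 side chain, which is the normal course for a 2-substituted cyclopentanone and gives the hydroxyl cis to that chain. The C3 hydroxyl of 9 is silylated first, because a free β-hydroxy ketone would undergo retro-aldol cleavage under basic organometallic conditions.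

**Key disconnection (9 ⇐ 4 + 7 + 6).** Two bonds on the cyclopentanone are cut: C5–CH3 and C3–C4. Forward, a copper-catalysed asymmetric transfer of methyl from 7 to the β-carbon of 4 creates the quaternary C5 and the aluminium enolate 8. Enolate 8 adds to aldehyde 6 to form C3–C4 and to set C4 and C3. Three stereocentres and both metathesis arms are therefore in place after one operation on an achiral enone. Epimerisation at C4 by enolisation after the aldol would invert C4 against a fixed C3 and is not a remedy for a poor facial ratio; the route relies on kinetic control and separation, and 9 is silylated promptly.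

**Building blocks (4 ⇐ 1 + 2; 6 ⇐ 5).** Enone 4 comes from 1,2-addition of 2 to the vinylogous ester 1 and acidic transposition. Aldehyde 6 comes from oxidation of 5. Both are one-step preparations from commercial materials, so the risk of the route is concentrated in the key step.

## Alternatives that were turned down

**Alternative 1:** Rhodium-catalysed (5+2) cycloaddition. The disconnection cuts C4–C5 and C2–C3 and traces the bicycle A1 (C3=C4 and C9=C10 dienes, C10 as enol silane) to the acyclic enyne A2. A2 is a 1-siloxy-1-vinylcyclopropane whose trisubstituted alkene carries the C5 methyl and a three-carbon tether to a propargylic tertiary alcohol. Forward, [Rh(CO)2Cl]2 would close both rings and form the quaternary centre in one catalytic, atom-economical step. On ring construction this is stronger than the chosen route, which forms no ring in its key step. Against it for this target: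
- C5 would be set only by remote induction from the C8 carbinol across an sp-hybridised C4.
- The alkene partner is trisubstituted and carries the tether, which is a slow substrate class for this cycloaddition.
- A1 still lacks C3, C4 and C10 as stereocentres and lacks the C1 methylene. It needs hydroboration of C3=C4, α-methylenation of the C10 ketone and a 1,2-reduction from the methyl-bearing face, all under substrate control.
- A2 itself needs a multistep synthesis.

The chosen route offers three stereocentres set together on an achiral enone and building blocks made in one step each.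

**Alternative 2:** Gold-catalysed Conia-ene closure. The disconnection cuts C1–C2 of the ketone A3 and leads to the cyclopentane A4, which carries a methyl ketone enol silane on C4 and a silyl-protected propargylic carbinol arm on C5. Forward, Ph3PAuCl/AgOTf would activate the terminal alkyne for 7-exo-dig attack by the enol silane carbon, closing the ring and forming C1=CH2 in the same event. This is stronger than the chosen route at the exocyclic alkene, which needs no epoxide rearrangement, and C10 arrives as a pre-set propargylic centre. Against it:
- The key step builds no stereocentre. A4 must already contain C4, C5, C8 and C10, so the congested cyclopentane still has to be assembled, most plausibly by the same conjugate addition logic, with a longer arm.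
- Seven-membered exo-dig closures of enol silanes lie well outside the favourable five- and six-membered cases, and protodesilylation competes.
- A3 is a β,γ-unsaturated ketone whose alkene can slip into conjugation with C3.
- The C3 ketone must afterwards be reduced from the β face, which is screened by the C5 methyl.

The chosen route fixes C3 in the bond-forming step itself and never passes through a C3 ketone.

**Alternative 3:** Enzymatic cyclisation. The disconnection cuts C5–C9 and C4–C8 of the hydrocarbon daucene A5 and leads to farnesyl diphosphate A6. Forward, a class 1 sesquiterpene synthase of the daucene/carotol family would ionise A6 and deliver the whole carbon skeleton with C5 in the required configuration in one step. In skeletal bond economy no chemical route matches this. Against it: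
- A5 has no oxygen. C3, C8 and C10 would all have to be oxidised late, on a diene whose tetrasubstituted C4=C8 alkene must be converted into C8-OH/C4-H with trans fusion while C3 is oxidised allylically and the C1=C10 alkene is spared until its turn.
- Regio-, chemo- and stereoselectivity would each have to be solved on a hydrocarbon with no directing group.
- The enzyme and A6, or an engineered producer strain, are not catalogue reagents.

The chosen route is longer in skeletal steps but brings the C3 and C8 oxygens in with the building blocks and sets every centre by a defined, reagent- or substrate-controlled event.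

Key step: step 3

Assumption: the ligand L* [O,O′-1,1′-binaphthyl-2,2′-diyl N,N-bis(1-phenylethyl)phosphoramidite, the diastereomer with like configurations at the axis and both benzylic centres] is used as whichever enantiomer a test reaction shows to give the configuration drawn at C5.

## Route

Step 1
Reactants: 1 3-ethoxycyclopent-2-en-1-one; 2 allylmagnesium bromide
Product: 4 3-(prop-2-en-1-yl)cyclopent-2-en-1-one, via magnesium alkoxide 3 (not isolated)
Conditions: THF, 0 °C; then 1 M HCl, 0 °C, short contact
Reagents that add atoms: water, O
Why: Stork–Danheiser sequence: the Grignard reagent adds 1,2 to the vinylogous ester carbonyl, and dilute acid ionises the tertiary allylic alcohol and hydrolyses the enol ether, transposing the carbonyl. Short, cold acid contact keeps the allyl double bond out of conjugation.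

Step 2
Reactants: 5 3-methylbut-3-en-1-ol
Product: 6 3-methylbut-3-enal
Conditions: Dess–Martin periodinane, NaHCO3, CH2Cl2, 0 °C to rt; filtered, used at once as a titrated solution
Reagents that add atoms: none
Why: Dess–Martin oxidation of a primary alcohol under buffered, amine-free conditions, so the β,γ-alkene is not moved into conjugation. The volatile aldehyde is not isolated neat.

Step 3
Reactants: 4 3-(prop-2-en-1-yl)cyclopent-2-en-1-one; 7 trimethylaluminium; 6 3-methylbut-3-enal
Product: 9 (2S,3R)-2-[(1S)-1-hydroxy-3-methylbut-3-en-1-yl]-3-methyl-3-(prop-2-en-1-yl)cyclopentan-1-one, via aluminium enolate 8 (not isolated)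
Conditions: Cu(OTf)2 (5 mol %), L* (10 mol %; enantiomer chosen to give 9), AlMe3 (1.5 equiv), Et2O, −30 °C; then 6 (2.5 equiv), −78 to −40 °C; aq. KNaC4H4O6
Reagents that add atoms: none
Why: Cu(OTf)2 is reduced by AlMe3 to a ligand-bound monovalent copper methyl species, which complexes enone 4 and adds at C5 to a trivalent copper intermediate; reductive elimination forms C5–CH3 and the regiodefined dimethylaluminium enolate 8. The closest known reaction type is the copper/phosphoramidite-catalysed asymmetric conjugate addition of trialkylaluminium reagents to β-substituted cyclic enones with aldol trapping of the aluminium enolate. No ring is closed; the step makes two skeletal bonds, C5–CH3 and C3–C4. C5 is set by the ligand, which differentiates the two enone faces in the copper π-complex. C4 is set by approach of aldehyde 6 to the enolate face anti to the allyl group, the larger substituent on the adjacent quaternary carbon, so the new chain ends up cis to the methyl group. C3 is set by the closed six-membered Zimmerman–Traxler transition state: the ring-bound enolate is necessarily E and the methallyl residue of 6 sits equatorial, which gives the anti aldol found in 23. The step needs 1,4- over 1,2-methyl transfer (secured by copper catalysis at −30 °C), trapping of the enolate at C4 before it equilibrates (cold, immediate addition of 6), and survival of the isomerisable aldehyde (non-basic aluminium enolate, low temperature, excess 6 to absorb residual AlMe3). The C4 facial bias between methyl and allyl is the weakest element, and minor C3/C4 diastereomers are to be removed by chromatography here or after step 4.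

Step 4
Reactants: 9 the aldol product
Product: 10 (2S,3R)-3-methyl-2-[(1S)-3-methyl-1-(triethylsilyloxy)but-3-en-1-yl]-3-(prop-2-en-1-yl)cyclopentan-1-one
Conditions: Et3SiCl, imidazole, DMF, 0 °C to rt
Reagents that add atoms: triethylsilyl chloride, CC[Si](Cl)(CC)CC
Why: Standard silylation of a secondary alcohol. The silyl ether blocks retro-aldol cleavage in step 5, and imidazole is too weak a base to epimerise C4.

Step 5
Reactants: 10 the silylated ketone; 11 isopropylmagnesium chloride
Product: 12 (1R,2S,3R)-3-methyl-2-[(1S)-3-methyl-1-(triethylsilyloxy)but-3-en-1-yl]-1-(propan-2-yl)-3-(prop-2-en-1-yl)cyclopentan-1-ol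
Conditions: anhydrous CeCl3 (2.5 equiv), THF, then 11 (2.5 equiv), −78 °C; add 10, −78 to 0 °C; aq. NH4Cl
Reagents that add atoms: none
Why: Imamoto organocerium 1,2-addition: the weakly basic isopropylcerium reagent adds to the hindered, enolisable ketone instead of deprotonating or reducing it. It enters C8 anti to the C4 side chain (the α-substituent), which places isopropyl trans to that chain and the new hydroxyl cis to it, as in 23.

Step 6
Reactants: 12 the diene alcohol
Product: 13 trans-fused hydroazulene with C1(CH3)=C10H, (3S,4S,5R,8R)-1,5-dimethyl-8-(propan-2-yl)-3-(triethylsilyloxy)bicyclo[5.3.0]dec-1(10)-en-8-ol (skeleton numbering)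
Conditions: second-generation Grubbs catalyst (H2IMes)(PCy3)Cl2Ru=CHPh (5 mol %), CH2Cl2 (0.005 M), 40 °C
Reagents that add atoms: none
Why: Ring-closing metathesis between a monosubstituted and a 1,1-disubstituted alkene gives the trisubstituted cycloheptene. The catalyst initiates on the allyl arm, the arms sit on adjacent ring carbons, and the free tertiary alcohol is tolerated; no stereocentre is formed, as the trans fusion is already fixed at C4 and C5.

Step 7
Reactants: 13 the cycloheptene
Product: 14 1α,10α-epoxide, (1R,3S,4S,5R,8R,10S)-1,10-epoxy-1,5-dimethyl-8-(propan-2-yl)-3-(triethylsilyloxy)bicyclo[5.3.0]decan-8-ol (skeleton numbering)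
Conditions: mCPBA, NaHCO3, CH2Cl2, 0 °C
Reagents that add atoms: 3-chloroperoxybenzoic acid, OOC(=O)c1cccc(Cl)c1
Why: Prilezhaev epoxidation of the electron-rich trisubstituted alkene. In the chair-like cycloheptene the ring fusion holds the C5 methyl axial over the β face at C10 and the C3 silyloxy group equatorial, so the peracid should attack the α face and set C10 (S).

Step 8
Reactants: 14 the epoxide
Product: 15 (3S,4S,5R,8R,10S)-5-methyl-1-methylidene-8-(propan-2-yl)-3-(triethylsilyloxy)bicyclo[5.3.0]decane-8,10-diol (skeleton numbering)
Conditions: diethylaluminium 2,2,6,6-tetramethylpiperidide (4 equiv; from lithium 2,2,6,6-tetramethylpiperidide and Et2AlCl), toluene, 0 °C to rt; aq. KNaC4H4O6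
Reagents that add atoms: none
Why: Yamamoto-type isomerisation of an epoxide to an allylic alcohol: aluminium binds the epoxide oxygen and the amide nitrogen removes a syn β-proton through a cyclic transition state. The C1 methyl group, cis to the C10 hydrogen and the least hindered β-position, is deprotonated and the C1–O bond breaks, so the C10–O bond and its configuration are untouched. One equivalent of reagent is consumed by the C8 hydroxyl.

Step 9
Reactants: 15 the allylic alcohol
Product: 16 (3S,4S,5R,8R,10S)-10-(tert-butyldimethylsilyloxy)-5-methyl-1-methylidene-8-(propan-2-yl)-3-(triethylsilyloxy)bicyclo[5.3.0]decan-8-ol (skeleton numbering)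
Conditions: t-BuMe2SiCl, imidazole, DMF, rt
Reagents that add atoms: tert-butyldimethylsilyl chloride, CC(C)(C)[Si](C)(C)Cl
Why: Silyl chloride with imidazole silylates a secondary alcohol but not a hindered tertiary one; the C8 hydroxyl, flanked by isopropyl and the ring fusion, stays free.

Step 10
Reactants: 16 the bis-silyl ether
Product: 17 (3S,4S,5R,8R,10S)-10-(tert-butyldimethylsilyloxy)-5-methyl-1-methylidene-8-(propan-2-yl)bicyclo[5.3.0]decane-3,8-diol (skeleton numbering)
Conditions: pyridinium p-toluenesulfonate (0.2 equiv), MeOH/CH2Cl2, 0 °C
Reagents that add atoms: none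
Why: Mild acid-catalysed methanolysis removes a triethylsilyl ether far faster than a tert-butyldimethylsilyl ether. The conditions are too weak to ionise the allylic C10 oxygen or dehydrate C8.

Step 11
Reactants: 18 vanillic acid
Product: 20 4-(tert-butyldimethylsilyloxy)-3-methoxybenzoic acid, via bis-silyl derivative 19 (not isolated)
Conditions: t-BuMe2SiCl (2.5 equiv), imidazole, DMF, rt; then AcOH/THF/H2O, rt
Reagents that add atoms: tert-butyldimethylsilyl chloride, CC(C)(C)[Si](C)(C)Cl
Why: Exhaustive silylation of phenol and acid, then selective hydrolysis of the labile silyl ester, which leaves the aryl silyl ether. The phenol is masked so the acid cannot acylate itself in step 12.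

Step 12
Reactants: 20 4-(tert-butyldimethylsilyloxy)-3-methoxybenzoic acid; 17 the C3 alcohol
Product: 22 (3S,4S,5R,8R,10S)-10-(tert-butyldimethylsilyloxy)-8-hydroxy-5-methyl-1-methylidene-8-(propan-2-yl)bicyclo[5.3.0]decan-3-yl 4-(tert-butyldimethylsilyloxy)-3-methoxybenzoate (skeleton numbering), via mixed anhydride 21 (not isolated)
Conditions: 2,4,6-trichlorobenzoyl chloride, Et3N, THF, rt; then 17, DMAP, toluene, rt to 50 °C
Reagents that add atoms: none
Why: Yamaguchi esterification: DMAP attacks the mixed anhydride 21 at the less hindered vanilloyl carbonyl, and the acylpyridinium acylates the only free secondary hydroxyl. The tertiary C8 hydroxyl does not react, and C3 keeps its configuration because the C3–O bond is not broken.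

Step 13
Reactants: 22 the protected ester
Product: 23 target, (3S,4S,5R,8R,10S)-8,10-dihydroxy-5-methyl-1-methylidene-8-(propan-2-yl)bicyclo[5.3.0]decan-3-yl 4-hydroxy-3-methoxybenzoate (skeleton numbering)
Conditions: HF·pyridine, pyridine, THF, 0 °C to rt
Reagents that add atoms: none
Why: Fluoride cleavage of the aryl and the secondary silyl ether under buffered conditions that leave the aryl ester, the allylic alcohol and the tertiary alcohol intact; no stereocentre is touched.

## Compound list

1 | 3-ethoxycyclopent-2-en-1-one | CCOC1=CC(=O)CC1 | starting material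
2 | allylmagnesium bromide | C=CC[Mg]Br | starting material
3 | bromomagnesium 3-ethoxy-1-(prop-2-en-1-yl)cyclopent-2-en-1-olate (racemic, not isolated) | C=CCC1(O[Mg]Br)C=C(OCC)CC1 | intermediate
4 | 3-(prop-2-en-1-yl)cyclopent-2-en-1-one | C=CCC1=CC(=O)CC1 | intermediate
5 | 3-methylbut-3-en-1-ol | CC(=C)CCO | starting material
6 | 3-methylbut-3-enal | CC(=C)CC=O | intermediate
7 | trimethylaluminium | C[Al](C)C | starting material
8 | dimethylaluminium enolate of (R)-3-methyl-3-(prop-2-en-1-yl)cyclopentanone, enolised towards C4 (not isolated) | C=CC[C@@]1(C)CCC(O[Al](C)C)=C1 | intermediate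
9 | (2S,3R)-2-[(1S)-1-hydroxy-3-methylbut-3-en-1-yl]-3-methyl-3-(prop-2-en-1-yl)cyclopentan-1-one | C=C(C)C[C@H](O)[C@@H]1[C@](C)(CCC1=O)CC=C | intermediate
10 | (2S,3R)-3-methyl-2-[(1S)-3-methyl-1-(triethylsilyloxy)but-3-en-1-yl]-3-(prop-2-en-1-yl)cyclopentan-1-one | C=C(C)C[C@H](O[Si](CC)(CC)CC)[C@@H]1[C@](C)(CCC1=O)CC=C | intermediate
11 | isopropylmagnesium chloride | CC(C)[Mg]Cl | starting material
12 | (1R,2S,3R)-3-methyl-2-[(1S)-3-methyl-1-(triethylsilyloxy)but-3-en-1-yl]-1-(propan-2-yl)-3-(prop-2-en-1-yl)cyclopentan-1-ol | C=C(C)C[C@H](O[Si](CC)(CC)CC)[C@@H]1[C@](C)(CC[C@@]1(O)C(C)C)CC=C | intermediate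
13 | (3S,4S,5R,8R)-1,5-dimethyl-8-(propan-2-yl)-3-(triethylsilyloxy)bicyclo[5.3.0]dec-1(10)-en-8-ol, trans-fused (skeleton numbering) | CC=1C[C@H](O[Si](CC)(CC)CC)[C@@H]2[C@](C)(CC[C@@]2(O)C(C)C)CC=1 | intermediate
14 | (1R,3S,4S,5R,8R,10S)-1,10-epoxy-1,5-dimethyl-8-(propan-2-yl)-3-(triethylsilyloxy)bicyclo[5.3.0]decan-8-ol, epoxide on the α face (skeleton numbering) | C[C@@]12C[C@H](O[Si](CC)(CC)CC)[C@@H]3[C@](C)(CC[C@@]3(O)C(C)C)C[C@@H]1O2 | intermediate
15 | (3S,4S,5R,8R,10S)-5-methyl-1-methylidene-8-(propan-2-yl)-3-(triethylsilyloxy)bicyclo[5.3.0]decane-8,10-diol (skeleton numbering) | C=C1C[C@H](O[Si](CC)(CC)CC)[C@@H]2[C@](C)(CC[C@@]2(O)C(C)C)C[C@@H]1O | intermediate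
16 | (3S,4S,5R,8R,10S)-10-(tert-butyldimethylsilyloxy)-5-methyl-1-methylidene-8-(propan-2-yl)-3-(triethylsilyloxy)bicyclo[5.3.0]decan-8-ol (skeleton numbering) | C=C1C[C@H](O[Si](CC)(CC)CC)[C@@H]2[C@](C)(CC[C@@]2(O)C(C)C)C[C@@H]1O[Si](C)(C)C(C)(C)C | intermediate
17 | (3S,4S,5R,8R,10S)-10-(tert-butyldimethylsilyloxy)-5-methyl-1-methylidene-8-(propan-2-yl)bicyclo[5.3.0]decane-3,8-diol (skeleton numbering) | C=C1C[C@H](O)[C@@H]2[C@](C)(CC[C@@]2(O)C(C)C)C[C@@H]1O[Si](C)(C)C(C)(C)C | intermediate
18 | vanillic acid (4-hydroxy-3-methoxybenzoic acid) | COc1cc(C(=O)O)ccc1O | starting material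
19 | tert-butyldimethylsilyl 4-(tert-butyldimethylsilyloxy)-3-methoxybenzoate (not isolated) | COc1cc(C(=O)O[Si](C)(C)C(C)(C)C)ccc1O[Si](C)(C)C(C)(C)C | intermediate
20 | 4-(tert-butyldimethylsilyloxy)-3-methoxybenzoic acid | COc1cc(C(=O)O)ccc1O[Si](C)(C)C(C)(C)C | intermediate
21 | 4-(tert-butyldimethylsilyloxy)-3-methoxybenzoic 2,4,6-trichlorobenzoic anhydride (not isolated) | COc1cc(C(=O)OC(=O)c2c(Cl)cc(Cl)cc2Cl)ccc1O[Si](C)(C)C(C)(C)C | intermediate
22 | (3S,4S,5R,8R,10S)-10-(tert-butyldimethylsilyloxy)-8-hydroxy-5-methyl-1-methylidene-8-(propan-2-yl)bicyclo[5.3.0]decan-3-yl 4-(tert-butyldimethylsilyloxy)-3-methoxybenzoate (skeleton numbering) | C=C1C[C@H](OC(=O)c2ccc(O[Si](C)(C)C(C)(C)C)c(OC)c2)[C@@H]2[C@](C)(CC[C@@]2(O)C(C)C)C[C@@H]1O[Si](C)(C)C(C)(C)C | intermediate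
23 | (3S,4S,5R,8R,10S)-8,10-dihydroxy-5-methyl-1-methylidene-8-(propan-2-yl)bicyclo[5.3.0]decan-3-yl 4-hydroxy-3-methoxybenzoate (skeleton numbering) | C=C1C[C@H](OC(=O)c2ccc(O)c(OC)c2)[C@@H]2[C@](C)(CC[C@@]2(O)C(C)C)C[C@@H]1O | target

## Step count and least certain steps

Total: 13 steps. Longest linear sequence: 11 steps (1, 3, 4, 5, 6, 7, 8, 9, 10, 12, 13); steps 2 and 11 are side branches.

**Step 3 (key step).** Three things can go wrong.
- Enantiofacial discrimination may be lower on a five-membered enone than on six-membered ones, because the flatter ring gives the ligand less to grip.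
- Face selection at C4 may be poor, because methyl and allyl on C5 differ little in size near the enolate carbon.
- The aldol may be eroded by methyl transfer from residual AlMe3 to the aldehyde or by isomerisation of the β,γ-unsaturated aldehyde.

The fallback separates the two events. It sets out from 4: the same conjugate addition is quenched with trimethylsilyl triflate, and the product is isolated as (3R)-3-methyl-3-(prop-2-en-1-yl)-1-(trimethylsilyloxy)cyclopent-1-ene F1, which can be purified and assayed for enantiopurity. MeLi in THF then gives the lithium enolate of (R)-3-methyl-3-(prop-2-en-1-yl)cyclopentanone F2, free of aluminium methyl species. F2 is treated with 6 at −78 °C through the same closed transition state, and the sequence comes back to the route at 9.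

**Step 5.** The likely failures are enolisation of the hindered ketone towards C4 with loss of the β-silyloxy group, reduction by β-hydride transfer from the isopropyl reagent, and incomplete facial control on the flexible monocyclic ketone. The fallback changes the order of ring closure and addition. It sets out from 10, which is cyclised first with the same ruthenium catalyst to the trans-fused (3S,4S,5R)-1,5-dimethyl-3-(triethylsilyloxy)bicyclo[5.3.0]dec-1(10)-en-8-one F3. On this rigid bicycle the β face of C8 is screened by the angular methyl and the C3 carbon, and addition of the isopropylcerium reagent from the α face returns the route at 13.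

**Step 7.** The failure would be poor facial selectivity, if the seven-membered ring populates a twist form in which the C5 methyl no longer covers the β face. The fallback uses a directing group in place of steric bias. It sets out from 13, which is desilylated with Bu4NF to (3S,4S,5R,8R)-1,5-dimethyl-8-(propan-2-yl)bicyclo[5.3.0]dec-1(10)-ene-3,8-diol F4. The α-oriented homoallylic C3 hydroxyl then delivers oxygen from VO(acac)2/t-BuOOH to the α face, giving (1R,3S,4S,5R,8R,10S)-1,10-epoxy-1,5-dimethyl-8-(propan-2-yl)bicyclo[5.3.0]decane-3,8-diol F5. Selective silylation of the secondary C3 hydroxyl with Et3SiCl/imidazole returns the route at 14.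

**Step 8.** The failures would be proton removal from the C2 or C9 ring methylene in place of the methyl group, or Lewis-acid-induced hydride shift of the epoxide to a ketone. The fallback replaces the ionic elimination by a radical one and makes no new isolable compound (entry F0 below). It sets out from 14, which is treated with the trivalent titanium reagent Cp2TiCl (from Cp2TiCl2 and manganese powder, THF). The C1–O bond is cleaved homolytically to the tertiary C1 radical, a second equivalent traps the radical, and β-hydride elimination towards the methyl group gives the exocyclic alkene; the route is rejoined at 15.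

**Step 10.** The failure would be loss or migration of the wrong silyl group, so that the C3 and C10 hydroxyls are no longer distinguished. The fallback installs the ester before the C10 oxygen exists. It sets out from 13, which is desilylated to the diol F4 described above. F4 is acylated with 21 (made from 20 as in step 12) to (3S,4S,5R,8R)-8-hydroxy-1,5-dimethyl-8-(propan-2-yl)bicyclo[5.3.0]dec-1(10)-en-3-yl 4-(tert-butyldimethylsilyloxy)-3-methoxybenzoate F6. mCPBA epoxidation gives the 1α,10α-epoxide of that ester F7. The ester-tolerant Cp2TiCl isomerisation then gives (3S,4S,5R,8R,10S)-8,10-dihydroxy-5-methyl-1-methylidene-8-(propan-2-yl)bicyclo[5.3.0]decan-3-yl 4-(tert-butyldimethylsilyloxy)-3-methoxybenzoate F8. HF·pyridine removes the aryl silyl ether and the route is rejoined at 23.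

## Further compounds

F1 | step 3 | (3R)-3-methyl-3-(prop-2-en-1-yl)-1-(trimethylsilyloxy)cyclopent-1-ene | C=CC[C@@]1(C)CCC(O[Si](C)(C)C)=C1
F2 | step 3 | lithium enolate of (R)-3-methyl-3-(prop-2-en-1-yl)cyclopentanone, enolised towards C4 | C=CC[C@@]1(C)CCC(O[Li])=C1
F3 | step 5 | (3S,4S,5R)-1,5-dimethyl-3-(triethylsilyloxy)bicyclo[5.3.0]dec-1(10)-en-8-one, trans-fused (skeleton numbering) | CC=1C[C@H](O[Si](CC)(CC)CC)[C@@H]2[C@](C)(CCC2=O)CC=1
F4 | step 7 | (3S,4S,5R,8R)-1,5-dimethyl-8-(propan-2-yl)bicyclo[5.3.0]dec-1(10)-ene-3,8-diol (skeleton numbering) | CC=1C[C@H](O)[C@@H]2[C@](C)(CC[C@@]2(O)C(C)C)CC=1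
F5 | step 7 | (1R,3S,4S,5R,8R,10S)-1,10-epoxy-1,5-dimethyl-8-(propan-2-yl)bicyclo[5.3.0]decane-3,8-diol (skeleton numbering) | C[C@@]12C[C@H](O)[C@@H]3[C@](C)(CC[C@@]3(O)C(C)C)C[C@@H]1O2
F0 | step 8 | none | none
F6 | step 10 | (3S,4S,5R,8R)-8-hydroxy-1,5-dimethyl-8-(propan-2-yl)bicyclo[5.3.0]dec-1(10)-en-3-yl 4-(tert-butyldimethylsilyloxy)-3-methoxybenzoate (skeleton numbering) | CC=1C[C@H](OC(=O)c3ccc(O[Si](C)(C)C(C)(C)C)c(OC)c3)[C@@H]2[C@](C)(CC[C@@]2(O)C(C)C)CC=1
F7 | step 10 | (1R,3S,4S,5R,8R,10S)-1,10-epoxy-8-hydroxy-1,5-dimethyl-8-(propan-2-yl)bicyclo[5.3.0]decan-3-yl 4-(tert-butyldimethylsilyloxy)-3-methoxybenzoate (skeleton numbering) | C[C@@]12C[C@H](OC(=O)c4ccc(O[Si](C)(C)C(C)(C)C)c(OC)c4)[C@@H]3[C@](C)(CC[C@@]3(O)C(C)C)C[C@@H]1O2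
F8 | step 10 | (3S,4S,5R,8R,10S)-8,10-dihydroxy-5-methyl-1-methylidene-8-(propan-2-yl)bicyclo[5.3.0]decan-3-yl 4-(tert-butyldimethylsilyloxy)-3-methoxybenzoate (skeleton numbering) | C=C1C[C@H](OC(=O)c2ccc(O[Si](C)(C)C(C)(C)C)c(OC)c2)[C@@H]2[C@](C)(CC[C@@]2(O)C(C)C)C[C@@H]1O
A1 | alternative 1 | (5R,8R)-10-(tert-butyldimethylsilyloxy)-5-methyl-8-(propan-2-yl)bicyclo[5.3.0]deca-3,9-dien-8-ol (skeleton numbering) | C1CC=C2[C@](C)(CC[C@@]2(O)C(C)C)C=C1O[Si](C)(C)C(C)(C)C
A2 | alternative 1 | (3R,6E)-7-[1-(tert-butyldimethylsilyloxy)cyclopropyl]-6-methyl-3-(propan-2-yl)hept-6-en-1-yn-3-ol | C#C[C@](O)(C(C)C)CC/C(C)=C/C1(O[Si](C)(C)C(C)(C)C)CC1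
A3 | alternative 2 | (4R,5R,8R,10S)-10-(tert-butyldimethylsilyloxy)-5-methyl-1-methylidene-8-(propan-2-yl)-8-(triethylsilyloxy)bicyclo[5.3.0]decan-3-one (skeleton numbering) | C=C1CC(=O)[C@@H]2[C@](C)(CC[C@@]2(O[Si](CC)(CC)CC)C(C)C)C[C@@H]1O[Si](C)(C)C(C)(C)C
A4 | alternative 2 | cyclopentane bearing a 1-(tert-butyldimethylsilyloxy)ethenyl group on C4, a (2S)-2-(tert-butyldimethylsilyloxy)but-3-yn-1-yl arm and methyl on C5, and isopropyl and triethylsilyloxy on C8 (skeleton numbering) | C=C(O[Si](C)(C)C(C)(C)C)[C@@H]1[C@](C)(CC[C@@]1(O[Si](CC)(CC)CC)C(C)C)C[C@@H](C#C)O[Si](C)(C)C(C)(C)C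
A5 | alternative 3 | daucene (dauca-4,8-diene) | CC1=CC[C@@]2(C)CCC(C(C)C)=C2CC1
A6 | alternative 3 | (2E,6E)-farnesyl diphosphate | CC(C)=CCC/C(C)=C/CC/C(C)=C/COP(=O)(O)OP(=O)(O)O
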